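**Retrosynthetic overview**

1. Target ⇐ 3,19-acetonide of andrographolide (C14 acetylation, acetonide removal). The lactone ring is formed last, not by aldol condensation but by Pd-catalysed carbonylative lactonisation (C16 from CO) of an (E)-13-iodo-14,15-diol made by syn-hydrostannation/iodination of a C12≡C13 alkyne.
2. C3-OH and C19-OH ⇐ LiAlH4 reduction of a 3-oxo-19-ester (auxiliary released); C18 ⇐ face-selective C-methylation of the bicyclic β-keto ester.
3. Key step: ring A, then ring B, C5/C9/C10 and the exocyclic C8=C17 alkene are made in one operation by a trivalent manganese/divalent copper oxidative radical bicyclisation of an acyclic (–)-8-phenylmenthyl β-keto ester that already carries C1–C15 as a skipped enyne (bonds C4–C5, then C10–C9).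
4. Acyclic precursor ⇐ acetoacetate dianion + C10 allylic bromide; skipped enyne ⇐ copper-catalysed coupling of 8-hydroxygeranyl chloride with (S)-3,4-bis(silyloxy)but-1-yne (C14 from D-glyceraldehyde acetonide).

Assumption: the entry is 14-O-acetylandrographolide; labdane numbering (C1–C20) is used, and α/β mean the faces of the usual drawing, in which this series has 10-CH3 α, 5-H β and 9-H β.

**Route**

Step 1
Reactants: 1 (–)-8-phenylmenthol, (1R,2S,5R)-5-methyl-2-(2-phenylpropan-2-yl)cyclohexan-1-ol; 2 2,2,6-trimethyl-4H-1,3-dioxin-4-one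
Product: 3 (–)-8-phenylmenthyl 3-oxobutanoate
Conditions: xylene, 140 °C, acetone distilled off
Reagents that add atoms: none
Why: Acetoacetylation: thermal retro-hetero-Diels–Alder of the dioxinone gives acetylketene, which acylates the hindered secondary alcohol without touching its stereocentres.

Step 2
Reactants: 4 (R)-2,2-dimethyl-1,3-dioxolane-4-carbaldehyde
Product: 5 (S)-4-ethynyl-2,2-dimethyl-1,3-dioxolane
Conditions: dimethyl (1-diazo-2-oxopropyl)phosphonate, K2CO3, MeOH, 0 °C to rt
Reagents that add atoms: dimethyl (1-diazo-2-oxopropyl)phosphonate, CC(=O)C(=[N+]=[N-])P(=O)(OC)OC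
Why: Ohira–Bestmann (Seyferth–Gilbert) homologation turns CHO into C≡CH under conditions mild enough to keep the α-alkoxy stereocentre (the descriptor changes from R to S only through the priority rules).

Step 3
Reactants: 5 (S)-4-ethynyl-2,2-dimethyl-1,3-dioxolane
Product: 6 (S)-but-3-yne-1,2-diol
Conditions: HCl (cat.), H2O/THF, rt
Reagents that add atoms: none
Why: Acid-catalysed acetal hydrolysis frees the diol so that it can be re-protected as silyl ethers, which, unlike a terminal acetonide, tolerate the lanthanide Lewis acid of step 9.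

Step 4
Reactants: 6 (S)-but-3-yne-1,2-diol
Product: 7 (S)-3,4-bis(tert-butyldimethylsilyloxy)but-1-yne
Conditions: TBSCl (2.3 equiv), imidazole, DMF, rt
Reagents that add atoms: tert-butyldimethylsilyl chloride, CC(C)(C)[Si](C)(C)Cl
Why: Standard imidazole-mediated silylation of both hydroxyls; the carbinol stereocentre (future C14) is not involved.

Step 5
Reactants: 8 geranyl chloride, (2E)-1-chloro-3,7-dimethylocta-2,6-diene
Product: 9 (2E,6E)-8-chloro-2,6-dimethylocta-2,6-dien-1-ol
Conditions: SeO2 (10 mol%), t-BuOOH (3 equiv), salicylic acid (10 mol%), CH2Cl2, 0 °C to rt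
Reagents that add atoms: tert-butyl hydroperoxide, CC(C)(C)OO
Why: Riley allylic oxidation (ene reaction then [2,3]-sigmatropic shift) hydroxylates the E-methyl of the terminal alkene only, because the other alkene is deactivated by the allylic chloride, and the [2,3] shift delivers the (E)-allylic alcohol.

Step 6
Reactants: 9 (2E,6E)-8-chloro-2,6-dimethylocta-2,6-dien-1-ol; 7 (S)-3,4-bis(tert-butyldimethylsilyloxy)but-1-yne
Product: 11 (2E,6E,11S)-11,12-bis(tert-butyldimethylsilyloxy)-2,6-dimethyldodeca-2,6-dien-9-yn-1-ol, via allylic iodide 10 (not isolated)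
Conditions: CuI (10 mol%), NaI (1.2 equiv), K2CO3 (1.5 equiv), DMF, rt, argon
Reagents that add atoms: sodium iodide, [Na+].[I-] (iodine in 10 only, none in 11)
Why: Finkelstein exchange followed by copper acetylide allylic substitution at the primary carbon (copper-catalysed allyl–alkynyl coupling) gives the skipped enyne with both E-alkenes and the free alcohol untouched.

Step 7
Reactants: 11 (2E,6E,11S)-11,12-bis(tert-butyldimethylsilyloxy)-2,6-dimethyldodeca-2,6-dien-9-yn-1-ol
Product: 12 (2E,6E,11S)-1-bromo-11,12-bis(tert-butyldimethylsilyloxy)-2,6-dimethyldodeca-2,6-dien-9-yne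
Conditions: CBr4, PPh3, CH2Cl2, 0 °C
Reagents that add atoms: carbon tetrabromide, BrC(Br)(Br)Br
Why: Appel bromination of the primary allylic alcohol proceeds by direct displacement at 0 °C without allylic transposition and leaves silyl ethers and the enyne alone.

Step 8
Reactants: 12 (2E,6E,11S)-1-bromo-11,12-bis(tert-butyldimethylsilyloxy)-2,6-dimethyldodeca-2,6-dien-9-yne; 3 (–)-8-phenylmenthyl 3-oxobutanoate
Product: 13 (–)-8-phenylmenthyl (6E,10E,15S)-15,16-bis(tert-butyldimethylsilyloxy)-6,10-dimethyl-3-oxohexadeca-6,10-dien-13-ynoate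
Conditions: 3 (1.2 equiv), LiN(i-Pr)2 (2.4 equiv), THF, –78 to 0 °C; then 12, 0 °C; aqueous quench
Reagents that add atoms: none
Why: Weiler dianion alkylation: the more reactive terminal (γ) carbanion of the acetoacetate dianion displaces the allylic bromide, forming the C1–C2 bond and completing the acyclic C1–C15 precursor.

Step 9
Reactants: 13 (–)-8-phenylmenthyl (6E,10E,15S)-15,16-bis(tert-butyldimethylsilyloxy)-6,10-dimethyl-3-oxohexadeca-6,10-dien-13-ynoate
Product: 14 (–)-8-phenylmenthyl (14S)-14,15-bis(tert-butyldimethylsilyloxy)-3-oxo-16,18-dinorlabd-8(17)-en-12-yn-19-oate (5β-H, 9β-H, 10α-CH3; ester equatorial, C4 epimerisable)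
Conditions: Mn(OAc)3·2H2O (2.2 equiv), Cu(OAc)2·H2O (0.5 equiv), Yb(OTf)3 (1.0 equiv), CF3CH2OH (0.02 M), –5 to 0 °C
Reagents that add atoms: none
Why: Snider-type oxidative free-radical polyene cyclisation with auxiliary control: the Yb-chelated β-keto ester radical made by Mn(OAc)3 is shielded on one face by the phenyl ring of the auxiliary, so C4 adds to C5 of the E-alkene from the open face (6-endo, ring A), the tertiary C10 radical closes ring B on C9 through a chair–chair transition state (trans fusion, 10-CH3 axial, C9 chain equatorial), and Cu(OAc)2 (re-oxidised by Mn(OAc)3) turns the C8 radical into the exocyclic alkene by β-hydride loss from C17; the (–)-auxiliary leads to the 10α-methyl series, the mirror image of the sense known for the (+)-auxiliary.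

Step 10
Reactants: 14 bicyclic β-keto ester
Product: 15 (–)-8-phenylmenthyl (14S)-14,15-bis(tert-butyldimethylsilyloxy)-3-oxo-16-norlabd-8(17)-en-12-yn-19-oate (4β-CH3 equatorial, 4α-ester axial)
Conditions: KOt-Bu (1.1 equiv), MeI (3 equiv), THF/t-BuOH, 0 °C to rt
Reagents that add atoms: iodomethane, CI
Why: C-Alkylation of the potassium enolate of a cyclic β-keto ester: MeI enters trans to the axial 10-CH3, which is also the face left open by the auxiliary phenyl ring, so the new methyl (C18) is equatorial and the ester (future C19) axial, which fixes the C4 quaternary centre.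

Step 11
Reactants: 15 methylated bicyclic keto ester
Product: 16 (14S)-14,15-bis(tert-butyldimethylsilyloxy)-16-norlabd-8(17)-en-12-yne-3α,19-diol
Conditions: LiAlH4 (4 equiv), THF, 0 to 45 °C; Fieser work-up
Reagents that add atoms: none
Why: Hydride reduction: axial attack on the C3 ketone gives the equatorial 3α-alkoxide, whose aluminate delivers hydride internally to the neighbouring axial ester to give C19H2OH and release the recoverable auxiliary, while silyl ethers and the unactivated internal alkyne are inert.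

Step 12
Reactants: 16 (14S)-14,15-bis(tert-butyldimethylsilyloxy)-16-norlabd-8(17)-en-12-yne-3α,19-diol
Product: 17 (14S)-14,15-bis(tert-butyldimethylsilyloxy)-3α,19-(isopropylidenedioxy)-16-norlabd-8(17)-en-12-yne
Conditions: 2,2-dimethoxypropane, PPTS (cat.), CH2Cl2, rt
Reagents that add atoms: 2,2-dimethoxypropane, COC(C)(C)OC
Why: Acid-catalysed transacetalisation closes the six-membered 1,3-dioxane across the syn 3α-OH/19-OH pair under conditions that leave the TBS ethers.

Step 13
Reactants: 17 acetonide bis-silyl ether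
Product: 18 (14S)-3α,19-(isopropylidenedioxy)-16-norlabd-8(17)-en-12-yne-14,15-diol
Conditions: TBAF·3H2O (2.5 equiv), THF, 0 °C to rt
Reagents that add atoms: none
Why: Fluoride-driven Si–O cleavage frees the propargylic 14-OH and the 15-OH without affecting the acetonide or the alkenes.

Step 14
Reactants: 18 (14S)-3α,19-(isopropylidenedioxy)-16-norlabd-8(17)-en-12-yne-14,15-diol
Product: 20 (12E)-13-iodo-3α,19-(isopropylidenedioxy)-16-norlabda-8(17),12-diene-14,15-diol, via vinylstannane 19 (not isolated)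
Conditions: Bu3SnH (1.2 equiv), PdCl2(PPh3)2 (3 mol%), THF, 0 °C; then I2 (1.2 equiv), CH2Cl2, 0 °C
Reagents that add atoms: tributyltin hydride, CCCC[SnH](CCCC)CCCC (tin in 19 only); iodine, II
Why: Pd-catalysed syn-hydrostannation puts tin on the alkyne carbon next to the carbinol (C13) and hydrogen cis to it on C12, and iododestannylation goes with retention, so C11 ends trans to iodine, which is the geometry of the target alkylidene.

Step 15
Reactants: 20 (12E)-13-iodo-3α,19-(isopropylidenedioxy)-16-norlabda-8(17),12-diene-14,15-diol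
Product: 21 3,19-O-isopropylideneandrographolide
Conditions: Pd(PPh3)4 (5 mol%), CO (1 atm), i-Pr2NEt (2 equiv), THF, 50 °C
Reagents that add atoms: carbon monoxide, [C-]#[O+]
Why: Carbonylative lactonisation: oxidative addition of zerovalent palladium to the C–I bond with retention, CO insertion and 5-exo capture of the acylpalladium by the primary 15-OH give the α-alkylidene-β-hydroxy-γ-butyrolactone with (E) geometry and the C14 carbinol untouched.

Step 16
Reactants: 21 3,19-O-isopropylideneandrographolide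
Product: 22 14-O-acetyl-3,19-O-isopropylideneandrographolide
Conditions: Ac2O (neat), 140 °C, 1 h
Reagents that add atoms: acetic anhydride, CC(=O)OC(C)=O
Why: Base-free acetylation of the only free hydroxyl (C14) avoids the elimination and allylic displacement that amine bases cause with this allylic acetate.

Step 17
Reactants: 22 14-O-acetyl-3,19-O-isopropylideneandrographolide
Product: 23 14-O-acetylandrographolide (target)
Conditions: AcOH/H2O (7:3), rt, 30 min
Reagents that add atoms: none
Why: Mild aqueous-acid hydrolysis of the 1,3-dioxane frees the 3-OH and 19-OH while the allylic acetate, lactone and both alkenes survive.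

**Compound list**

1 | (–)-8-phenylmenthol, (1R,2S,5R)-5-methyl-2-(2-phenylpropan-2-yl)cyclohexan-1-ol | CC(C)(c1ccccc1)[C@@H]1CC[C@@H](C)C[C@H]1O | starting material
2 | 2,2,6-trimethyl-4H-1,3-dioxin-4-one | CC1=CC(=O)OC(C)(C)O1 | starting material
3 | (–)-8-phenylmenthyl 3-oxobutanoate | CC(=O)CC(=O)O[C@@H]1C[C@H](C)CC[C@H]1C(C)(C)c1ccccc1 | intermediate
4 | (R)-2,2-dimethyl-1,3-dioxolane-4-carbaldehyde | O=C[C@H]1COC(C)(C)O1 | starting material
5 | (S)-4-ethynyl-2,2-dimethyl-1,3-dioxolane | C#C[C@H]1COC(C)(C)O1 | intermediate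
6 | (S)-but-3-yne-1,2-diol | C#C[C@H](O)CO | intermediate
7 | (S)-3,4-bis(tert-butyldimethylsilyloxy)but-1-yne | C#C[C@H](O[Si](C)(C)C(C)(C)C)CO[Si](C)(C)C(C)(C)C | intermediate
8 | geranyl chloride, (2E)-1-chloro-3,7-dimethylocta-2,6-diene | CC(C)=CCC/C(C)=C/CCl | starting material
9 | (2E,6E)-8-chloro-2,6-dimethylocta-2,6-dien-1-ol | OC/C(C)=C/CC/C(C)=C/CCl | intermediate
10 | (2E,6E)-8-iodo-2,6-dimethylocta-2,6-dien-1-ol (not isolated) | OC/C(C)=C/CC/C(C)=C/CI | intermediate
11 | (2E,6E,11S)-11,12-bis(tert-butyldimethylsilyloxy)-2,6-dimethyldodeca-2,6-dien-9-yn-1-ol | OC/C(C)=C/CC/C(C)=C/CC#C[C@H](O[Si](C)(C)C(C)(C)C)CO[Si](C)(C)C(C)(C)C | intermediate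
12 | (2E,6E,11S)-1-bromo-11,12-bis(tert-butyldimethylsilyloxy)-2,6-dimethyldodeca-2,6-dien-9-yne | BrC/C(C)=C/CC/C(C)=C/CC#C[C@H](O[Si](C)(C)C(C)(C)C)CO[Si](C)(C)C(C)(C)C | intermediate
13 | (–)-8-phenylmenthyl (6E,10E,15S)-15,16-bis(tert-butyldimethylsilyloxy)-6,10-dimethyl-3-oxohexadeca-6,10-dien-13-ynoate | O=C(CC(=O)CC/C(C)=C/CC/C(C)=C/CC#C[C@H](O[Si](C)(C)C(C)(C)C)CO[Si](C)(C)C(C)(C)C)O[C@@H]1C[C@H](C)CC[C@H]1C(C)(C)c1ccccc1 | intermediate
14 | (–)-8-phenylmenthyl (14S)-14,15-bis(tert-butyldimethylsilyloxy)-3-oxo-16,18-dinorlabd-8(17)-en-12-yn-19-oate (5β-H, 9β-H, 10α-CH3, equatorial ester, C4 epimerisable) | C=C1CC[C@@H]2[C@@H](C(=O)O[C@@H]3C[C@H](C)CC[C@H]3C(C)(C)c3ccccc3)C(=O)CC[C@@]2(C)[C@@H]1CC#C[C@H](O[Si](C)(C)C(C)(C)C)CO[Si](C)(C)C(C)(C)C | intermediate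
15 | (–)-8-phenylmenthyl (14S)-14,15-bis(tert-butyldimethylsilyloxy)-3-oxo-16-norlabd-8(17)-en-12-yn-19-oate (4β-CH3, axial 4α-ester, 5β-H, 9β-H, 10α-CH3) | C=C1CC[C@@H]2[C@](C)(C(=O)O[C@@H]3C[C@H](C)CC[C@H]3C(C)(C)c3ccccc3)C(=O)CC[C@@]2(C)[C@@H]1CC#C[C@H](O[Si](C)(C)C(C)(C)C)CO[Si](C)(C)C(C)(C)C | intermediate
16 | (14S)-14,15-bis(tert-butyldimethylsilyloxy)-16-norlabd-8(17)-en-12-yne-3α,19-diol (4β-CH3, 5β-H, 9β-H, 10α-CH3) | C=C1CC[C@@H]2[C@](C)(CO)[C@H](O)CC[C@@]2(C)[C@@H]1CC#C[C@H](O[Si](C)(C)C(C)(C)C)CO[Si](C)(C)C(C)(C)C | intermediate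
17 | (14S)-14,15-bis(tert-butyldimethylsilyloxy)-3α,19-(isopropylidenedioxy)-16-norlabd-8(17)-en-12-yne | C=C1CC[C@@H]2[C@](C)(COC(C)(C)O3)[C@H]3CC[C@@]2(C)[C@@H]1CC#C[C@H](O[Si](C)(C)C(C)(C)C)CO[Si](C)(C)C(C)(C)C | intermediate
18 | (14S)-3α,19-(isopropylidenedioxy)-16-norlabd-8(17)-en-12-yne-14,15-diol | C=C1CC[C@@H]2[C@](C)(COC(C)(C)O3)[C@H]3CC[C@@]2(C)[C@@H]1CC#C[C@H](O)CO | intermediate
19 | (12E)-13-(tributylstannyl)-3α,19-(isopropylidenedioxy)-16-norlabda-8(17),12-diene-14,15-diol (not isolated; C14 geometry as in 18) | C=C1CC[C@@H]2[C@](C)(COC(C)(C)O3)[C@H]3CC[C@@]2(C)[C@@H]1C/C=C(/[Sn](CCCC)(CCCC)CCCC)[C@H](O)CO | intermediate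
20 | (12E)-13-iodo-3α,19-(isopropylidenedioxy)-16-norlabda-8(17),12-diene-14,15-diol (C14 geometry as in 18) | C=C1CC[C@@H]2[C@](C)(COC(C)(C)O3)[C@H]3CC[C@@]2(C)[C@@H]1C/C=C(/I)[C@H](O)CO | intermediate
21 | 3,19-O-isopropylideneandrographolide (12E,14S) | C=C1CC[C@@H]2[C@](C)(COC(C)(C)O3)[C@H]3CC[C@@]2(C)[C@@H]1C/C=C1/C(=O)OC[C@H]1O | intermediate
22 | 14-O-acetyl-3,19-O-isopropylideneandrographolide | C=C1CC[C@@H]2[C@](C)(COC(C)(C)O3)[C@H]3CC[C@@]2(C)[C@@H]1C/C=C1/C(=O)OC[C@H]1OC(C)=O | intermediate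
23 | 14-O-acetylandrographolide (3R,4R,5S,9R,10S,12E,14S) | C=C1CC[C@@H]2[C@](C)(CO)[C@H](O)CC[C@@]2(C)[C@@H]1C/C=C1/C(=O)OC[C@H]1OC(C)=O | target

**Step count**

Total: 17 steps. Longest linear sequence: 15 steps (4 → 5 → 6 → 7 → 11 → 12 → 13 → 14 → 15 → 16 → 17 → 18 → 20 → 21 → 22 → 23, i.e. steps 2–4 and 6–17).

**Three steps most likely to fail**

Step 9 (radical bicyclisation). The risks are erosion of auxiliary control once the copper co-oxidant is present, further oxidation of the still enolisable product 14, a Δ7/Δ8(17) alkene mixture from the copper oxidation, and loss of a silyl ether to Yb(OTf)3. The fallback sets out from 12 and comes back at 16. Ester F8, made as in steps 1 and 8 from (+)-8-phenylmenthol (F6) via its acetoacetate F7, is C-methylated first (K2CO3, MeI, acetone, reflux) to the 2-methyl β-keto ester F1, a mixture of C2 epimers that does not matter because that centre becomes the radical. F1 is then cyclised under the classical lanthanide-free conditions (Mn(OAc)3·2H2O, Cu(OAc)2·H2O, AcOH, rt). The tertiary radical cannot be over-oxidised after cyclisation, and the unchelated chair transition state puts the ester axial and the methyl equatorial, so the C4 quaternary centre is created in the cyclisation itself and F9, the (+)-8-phenylmenthyl analogue of 15, is formed directly. Facial control by the auxiliary is expected to be opposite in sense and lower here, but the wrong-face isomers are diastereomers of F9 and are removed by chromatography. Reduction of F9 as in step 11 gives 16.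

Step 14 (hydrostannation/iodination). The risk is tin ending on C12 instead of C13, or protodestannylation, on an alkyne that is hindered on the carbinol side. The fallback sets out from 17 and comes back at 21, and it uses neither tin nor iodide. Only the primary silyl ether of 17 is removed (HF·pyridine, pyridine/THF, 0 °C) to give the 15-hydroxy 14-silyl ether F2. Pd-catalysed cyclocarbonylation of this homopropargylic alcohol (PdCl2(PPh3)2 and SnCl2 as catalysts, CO 7 atm, MeCN, 75 °C) then forms an alkoxycarbonyl–palladium at O15 that adds syn across the alkyne in the 5-exo sense. The carbonyl carbon can therefore only end on C13, and protonolysis of the C12–Pd bond gives the (E)-alkylidene lactone as its 14-O-TBS ether F3. Buffered desilylation (TBAF/AcOH, THF, 0 °C) returns 21.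

Step 15 (carbonylative lactonisation). The risk is that the vinylpalladium of the unprotected iodo diol loses β-hydroxide to give an allene, or that lactone closure is slow at this hindered centre. The fallback sets out from 20 and comes back at 21. The diol is silylated (TESCl, imidazole, CH2Cl2) to the bis-triethylsilyl ether F4. Iodine–lithium exchange (t-BuLi, 2.1 equiv, Et2O, –78 °C, retention of alkene geometry) and trapping with methyl chloroformate give the methyl (E)-enoate F5. Treatment with HF·pyridine in THF removes both silyl groups, and the freed 15-OH closes the γ-lactone with loss of methanol, giving 21.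

**Further compounds**

F1 | step 9 | (+)-8-phenylmenthyl (6E,10E,15S)-15,16-bis(tert-butyldimethylsilyloxy)-2,6,10-trimethyl-3-oxohexadeca-6,10-dien-13-ynoate (C2 epimers) | CC(C(=O)CC/C(C)=C/CC/C(C)=C/CC#C[C@H](O[Si](C)(C)C(C)(C)C)CO[Si](C)(C)C(C)(C)C)C(=O)O[C@H]1C[C@@H](C)CC[C@@H]1C(C)(C)c1ccccc1
F2 | step 14 | (14S)-14-(tert-butyldimethylsilyloxy)-3α,19-(isopropylidenedioxy)-16-norlabd-8(17)-en-12-yn-15-ol | C=C1CC[C@@H]2[C@](C)(COC(C)(C)O3)[C@H]3CC[C@@]2(C)[C@@H]1CC#C[C@H](O[Si](C)(C)C(C)(C)C)CO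
F3 | step 14 | 14-O-(tert-butyldimethylsilyl)-3,19-O-isopropylideneandrographolide | C=C1CC[C@@H]2[C@](C)(COC(C)(C)O3)[C@H]3CC[C@@]2(C)[C@@H]1C/C=C1/C(=O)OC[C@H]1O[Si](C)(C)C(C)(C)C
F4 | step 15 | (12E)-13-iodo-14,15-bis(triethylsilyloxy)-3α,19-(isopropylidenedioxy)-16-norlabda-8(17),12-diene | C=C1CC[C@@H]2[C@](C)(COC(C)(C)O3)[C@H]3CC[C@@]2(C)[C@@H]1C/C=C(/I)[C@H](O[Si](CC)(CC)CC)CO[Si](CC)(CC)CC
F5 | step 15 | methyl (12E)-14,15-bis(triethylsilyloxy)-3α,19-(isopropylidenedioxy)labda-8(17),12-dien-16-oate | C=C1CC[C@@H]2[C@](C)(COC(C)(C)O3)[C@H]3CC[C@@]2(C)[C@@H]1C/C=C(/C(=O)OC)[C@H](O[Si](CC)(CC)CC)CO[Si](CC)(CC)CC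
F6 | step 9 | (+)-8-phenylmenthol, (1S,2R,5S)-5-methyl-2-(2-phenylpropan-2-yl)cyclohexan-1-ol | CC(C)(c1ccccc1)[C@H]1CC[C@H](C)C[C@@H]1O
F7 | step 9 | (+)-8-phenylmenthyl 3-oxobutanoate | CC(=O)CC(=O)O[C@H]1C[C@@H](C)CC[C@@H]1C(C)(C)c1ccccc1
F8 | step 9 | (+)-8-phenylmenthyl (6E,10E,15S)-15,16-bis(tert-butyldimethylsilyloxy)-6,10-dimethyl-3-oxohexadeca-6,10-dien-13-ynoate | O=C(CC(=O)CC/C(C)=C/CC/C(C)=C/CC#C[C@H](O[Si](C)(C)C(C)(C)C)CO[Si](C)(C)C(C)(C)C)O[C@H]1C[C@@H](C)CC[C@@H]1C(C)(C)c1ccccc1
F9 | step 9 | (+)-8-phenylmenthyl (14S)-14,15-bis(tert-butyldimethylsilyloxy)-3-oxo-16-norlabd-8(17)-en-12-yn-19-oate (4β-CH3, axial 4α-ester, 5β-H, 9β-H, 10α-CH3) | C=C1CC[C@@H]2[C@](C)(C(=O)O[C@H]3C[C@@H](C)CC[C@@H]3C(C)(C)c3ccccc3)C(=O)CC[C@@]2(C)[C@@H]1CC#C[C@H](O[Si](C)(C)C(C)(C)C)CO[Si](C)(C)C(C)(C)C
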